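**Remarks on the chemistry.** Eremophilane numbering is used: ring A = C1–C5/C10, ring B = C5–C10, C14 on C5, C15 on C4, C11–C13 = isopropenyl. β is the face of the C5 methyl group. The target is read as (3R,4R,5R,7R,9R,10S), the cis-fused 3α,9β-bis(angeloyloxy)-10βH-eremophil-11-en-8-one. Compounds 7 and 11–16 are carried as epimer mixtures at C5 and C7; both centres are erased in step 13 (planar radical at C5, carbanion at C7).

**Retrosynthetic overview**
1. Target 23 ← diol 20 (double angeloylation with two equivalents of angelic acid) ← β-keto sulfone 18 (C9 enolate hydroxylation, then C7 desulfonylation).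
2. 18 ← cesium oxalate 16 in one operation: the C5 tertiary radical adds to C10 of a temporary seven-membered enoate lactone (C5–C10, ring A), then the sulfone-stabilised C7 carbanion takes over the lactone carbonyl C8 (C7–C8, ring B) and sets O3 free.
3. Enabling feature: O3 and C8 are 1,6-related (O3–C3–C2–C1–C10–C9–C8), so a lactone O3–C8(=O)–C9=C10 holds the acceptor on the α-face of the future ring A (cis fusion) and makes C8 an acyl donor. C5 is a methyl-bearing quaternary carbon (tertiary radical). C7 lies between C8 and the isopropenyl group (allyl sulfone carbanion).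
4. 16 ← lactone 14 (ring-closing metathesis of acrylate 13) ← diol 12 ← epoxide 7 + methallyl phenyl sulfone 10; C3/C4 come from an Evans syn-aldol of 1 with pent-4-enal 2.
5. Order of ring formation: temporary lactone (step 10), ring A then ring B (both step 13, lactone lost).

Key step: step 13

**Step 1**
Reactants: 1 (S)-4-benzyl-3-propionyloxazolidin-2-one; 2 pent-4-enal
Product: 3 (S)-4-benzyl-3-[(2S,3R)-3-hydroxy-2-methylhept-6-enoyl]oxazolidin-2-one
Conditions: Bu2BOTf, i-Pr2NEt, CH2Cl2, −78 → 0 °C; then H2O2, pH 7 buffer, MeOH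
Reagents that add atoms: none
Why: Evans syn-aldol; the Z-boron enolate reacts through a closed chair transition state with one face blocked by the benzyl group, which should set the C3 carbinol and C4 methyl centres as the (2S,3R) syn pair.

**Step 2**
Reactants: 3
Product: 4 (2S,3R)-3-hydroxy-N-methoxy-N,2-dimethylhept-6-enamide
Conditions: MeNH(OMe)·HCl, AlMe3, CH2Cl2, −10 → 0 °C
Reagents that add atoms: N,O-dimethylhydroxylamine hydrochloride, Cl.CNOC
Why: Aluminium-amide transamination of the N-acyloxazolidinone to the Weinreb amide, assisted by the free β-hydroxyl group, should release the auxiliary without touching either stereocentre.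

**Step 3**
Reactants: 4
Product: 5 (2S,3R)-3-(tert-butyldimethylsilyloxy)-N-methoxy-N,2-dimethylhept-6-enamide
Conditions: TBSOTf, 2,6-lutidine, CH2Cl2, −78 → 0 °C
Reagents that add atoms: tert-butyldimethylsilyl triflate, CC(C)(C)[Si](C)(C)OS(=O)(=O)C(F)(F)F
Why: Silylation of the secondary alcohol masks O3 for the basic carbanion steps that follow.

**Step 4**
Reactants: 5
Product: 6 (3S,4R)-4-(tert-butyldimethylsilyloxy)-3-methyloct-7-en-2-one
Conditions: MeMgBr, THF, 0 °C
Reagents that add atoms: methylmagnesium bromide, C[Mg]Br
Why: Weinreb ketone synthesis; the chelated tetrahedral intermediate should stop the addition at the methyl ketone, whose carbonyl carbon is the future C5 and whose methyl group is C14.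

**Step 5**
Reactants: 6
Product: 7 2-[(2S,3R)-3-(tert-butyldimethylsilyloxy)hept-6-en-2-yl]-2-methyloxirane (both epimers at the oxirane carbon C5)
Conditions: Me3S+ I−, n-BuLi, THF, −10 °C → rt
Reagents that add atoms: trimethylsulfonium iodide, C[S+](C)C.[I-]
Why: Corey–Chaykovsky epoxidation adds C6 as the oxirane CH2; the configuration at C5 need not be controlled because this carbon becomes a planar radical in step 13.

**Step 6**
Reactants: 8 sodium benzenesulfinate; 9 3-chloro-2-methylprop-1-ene
Product: 10 (2-methylallyl) phenyl sulfone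
Conditions: DMF, Bu4NI (cat.), rt
Reagents that add atoms: none
Why: SN2 S-alkylation of the sulfinate by the allylic chloride gives the allyl sulfone.

**Step 7**
Reactants: 7; 10
Product: 11 (6S,7R)-7-(tert-butyldimethylsilyloxy)-2,5,6-trimethyl-3-(phenylsulfonyl)undeca-1,10-dien-5-ol (epimers at C3 and C5 of this chain, which are C7 and C5 of the skeleton)
Conditions: 10, n-BuLi, THF, −78 °C; then 7, DMPU, −78 °C → rt
Reagents that add atoms: none
Why: The α-lithiated allyl sulfone should open the 2,2-disubstituted epoxide at its CH2 terminus (SN2), joining C6 to C7 and leaving the tertiary C5 alcohol; both new centres are erased later.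

**Step 8**
Reactants: 11
Product: 12 (6S,7R)-2,5,6-trimethyl-3-(phenylsulfonyl)undeca-1,10-diene-5,7-diol
Conditions: Bu4NF, THF, rt
Reagents that add atoms: none
Why: Fluoride-mediated desilylation frees the secondary C3 alcohol.

**Step 9**
Reactants: 12
Product: 13 (6S,7R)-5-hydroxy-2,5,6-trimethyl-3-(phenylsulfonyl)undeca-1,10-dien-7-yl acrylate
Conditions: acryloyl chloride, Et3N, CH2Cl2, −40 °C
Reagents that add atoms: acryloyl chloride, C=CC(=O)Cl
Why: O-acylation should be selective for the secondary alcohol because the tertiary C5 alcohol is far less reactive; the acryloyl carbons are the future C8 and C9.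

**Step 10**
Reactants: 13
Product: 14 (7R)-7-[(2S)-3-hydroxy-3,6-dimethyl-5-(phenylsulfonyl)hept-6-en-2-yl]-6,7-dihydrooxepin-2(5H)-one
Conditions: second-generation Grubbs catalyst (H2IMes)(PCy3)Cl2Ru=CHPh (5 mol%), CH2Cl2 (2 mM), 40 °C
Reagents that add atoms: none
Why: Ring-closing metathesis of the acrylate with the terminal alkene should close the seven-membered Z-enoate lactone O3–C8(=O)–C9=C10; the 1,1-disubstituted allyl sulfone alkene is a poor metathesis partner.

**Step 11**
Reactants: 14
Product: 15 methyl oxalate of the tertiary C5 alcohol of 14 (C5–O–CO–CO2Me)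
Conditions: ClC(O)CO2Me, Et3N, DMAP (cat.), CH2Cl2, 0 °C
Reagents that add atoms: methyl chlorooxoacetate, COC(=O)C(=O)Cl
Why: Acylation of the tertiary alcohol with the highly reactive oxalyl half-ester chloride installs the radical precursor.

**Step 12**
Reactants: 15
Product: 16 cesium oxalate of the tertiary C5 alcohol of 14 (C5–O–CO–CO2− Cs+)
Conditions: CsOH (1.0 equiv), THF/H2O, 0 °C, then evaporation
Reagents that add atoms: cesium hydroxide, [Cs+].[OH-]
Why: Selective saponification; a methyl oxalate hydrolyses far faster than the lactone, which should give the bench-stable cesium salt.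

**Step 13**
Reactants: 16
Product: 18 3α-hydroxy-7-(phenylsulfonyl)-10βH-eremophil-11-en-8-one, via bridged lactone 17 (not isolated)
Conditions: Ir[dF(CF3)ppy]2(dtbbpy)PF6 (2 mol%), dry DME/DMF 3:1 (5 mM), 450 nm LEDs, 60 °C; then AcOH
Reagents that add atoms: none
Why: Proposed new method: photoexcited trivalent iridium oxidises the oxalate, loss of two CO2 gives the tertiary C5 radical, this adds 6-exo-trig to C10 of the lactone enoate (ring A, giving the 2-oxabicyclo[3.2.2]nonanone 17), and divalent iridium reduces the α-lactone radical to the cesium enolate (radical–polar crossover). The enolate is quenched by the more acidic allyl sulfone C7–H, and the C7 carbanion then attacks the lactone carbonyl C8 6-exo-trig (ring B, Dieckmann-type acyl transfer), expelling the O3 alkoxide and releasing the strain of the bridged boat lactone. The closest known reactions are the decarboxylative Giese addition of tertiary oxalate-derived radicals to acrylates and the C-acylation of α-sulfonyl carbanions by esters; coupling them through an internal proton relay is new. C10 is fixed by the lactone tether, since C9 and O3 must end cis on ring A, which is the 10βH cis fusion; at C5 the planar radical should place the small CH3 beside the C4 methyl group and the sulfonyl-bearing arm on the lactone face, and only that epimer can reach C8; C3 and C4 are carried in from step 1. The step needs 6-exo addition at C10 to outrun reduction and intermolecular addition (high dilution, nucleophilic radical matched with an enoate β-carbon) and α- rather than γ-acylation of the allyl sulfone anion (six- versus eight-membered ring). C7 forms as an inconsequential epimer mixture, and both C5 epimers of 16 converge on the same radical.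

**Step 14**
Reactants: 18
Product: 19 3α,9β-dihydroxy-7-(phenylsulfonyl)-10βH-eremophil-11-en-8-one
Conditions: KN(SiMe3)2 (2.2 equiv), THF, −78 °C; 2-(phenylsulfonyl)-3-phenyloxaziridine; then AcOH
Reagents that add atoms: 2-(phenylsulfonyl)-3-phenyloxaziridine, O=S(=O)(c1ccccc1)N1OC1c1ccccc1
Why: Enolate α-hydroxylation with an N-sulfonyloxaziridine; only C9 can be enolised because C7 is quaternary, and attack on the convex β-face of the cis-decalin should give the equatorial 9β-alcohol.

**Step 15**
Reactants: 19
Product: 20 3α,9β-dihydroxy-10βH-eremophil-11-en-8-one (7β-isopropenyl)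
Conditions: SmI2 (2.5 equiv), THF/MeOH, −78 °C
Reagents that add atoms: none
Why: Reductive desulfonylation of a β-keto sulfone by electron transfer gives the samarium dienolate; kinetic axial α-protonation at C7 should leave the isopropenyl group equatorial (β) and unconjugated, and the C–S bond should cleave far faster than the α-hydroxy C–O bond at −78 °C.

**Step 16**
Reactants: 20; 21 angelic acid ((Z)-2-methylbut-2-enoic acid), of which two equivalents are built into the product
Product: 23 target CNP0174755.1 (3α,9β-bis(angeloyloxy)-10βH-eremophil-11-en-8-one), via mixed anhydride 22 (not isolated)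
Conditions: 21 (2.6 equiv), 2,4,6-trichlorobenzoyl chloride (2.6 equiv), Et3N, toluene, rt; then 20, 80 °C (no DMAP)
Reagents that add atoms: angelic acid (the second equivalent of 21), C/C=C(/C)C(=O)O
Why: Yamaguchi esterification; two molecules of the mixed anhydride should acylate the two secondary alcohols at C3 and C9, and leaving out the nucleophilic catalyst is what keeps the Z-geometry of the angelate.

**Compound list**
1 | (S)-4-benzyl-3-propionyloxazolidin-2-one | CCC(=O)N1[C@@H](Cc2ccccc2)COC1=O | starting material
2 | pent-4-enal | C=CCCC=O | starting material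
3 | (S)-4-benzyl-3-[(2S,3R)-3-hydroxy-2-methylhept-6-enoyl]oxazolidin-2-one | C=CCC[C@@H](O)[C@H](C)C(=O)N1C(=O)OC[C@@H]1Cc1ccccc1 | intermediate
4 | (2S,3R)-3-hydroxy-N-methoxy-N,2-dimethylhept-6-enamide | C=CCC[C@@H](O)[C@H](C)C(=O)N(C)OC | intermediate
5 | (2S,3R)-3-(tert-butyldimethylsilyloxy)-N-methoxy-N,2-dimethylhept-6-enamide | C=CCC[C@@H](O[Si](C)(C)C(C)(C)C)[C@H](C)C(=O)N(C)OC | intermediate
6 | (3S,4R)-4-(tert-butyldimethylsilyloxy)-3-methyloct-7-en-2-one | C=CCC[C@@H](O[Si](C)(C)C(C)(C)C)[C@H](C)C(C)=O | intermediate
7 | 2-[(2S,3R)-3-(tert-butyldimethylsilyloxy)hept-6-en-2-yl]-2-methyloxirane (C5 epimers) | C=CCC[C@@H](O[Si](C)(C)C(C)(C)C)[C@H](C)C1(C)CO1 | intermediate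
8 | sodium benzenesulfinate | [Na+].[O-]S(=O)c1ccccc1 | starting material
9 | 3-chloro-2-methylprop-1-ene | C=C(C)CCl | starting material
10 | (2-methylallyl) phenyl sulfone | C=C(C)CS(=O)(=O)c1ccccc1 | intermediate
11 | (6S,7R)-7-(tert-butyldimethylsilyloxy)-2,5,6-trimethyl-3-(phenylsulfonyl)undeca-1,10-dien-5-ol (C5/C7 epimers) | C=CCC[C@@H](O[Si](C)(C)C(C)(C)C)[C@H](C)C(C)(O)CC(C(C)=C)S(=O)(=O)c1ccccc1 | intermediate
12 | (6S,7R)-2,5,6-trimethyl-3-(phenylsulfonyl)undeca-1,10-diene-5,7-diol | C=CCC[C@@H](O)[C@H](C)C(C)(O)CC(C(C)=C)S(=O)(=O)c1ccccc1 | intermediate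
13 | (6S,7R)-5-hydroxy-2,5,6-trimethyl-3-(phenylsulfonyl)undeca-1,10-dien-7-yl acrylate | C=CCC[C@@H](OC(=O)C=C)[C@H](C)C(C)(O)CC(C(C)=C)S(=O)(=O)c1ccccc1 | intermediate
14 | (7R)-7-[(2S)-3-hydroxy-3,6-dimethyl-5-(phenylsulfonyl)hept-6-en-2-yl]-6,7-dihydrooxepin-2(5H)-one | O=C1O[C@@H]([C@H](C)C(C)(O)CC(C(C)=C)S(=O)(=O)c2ccccc2)CCC=C1 | intermediate
15 | methyl oxalate of the tertiary alcohol of 14 | O=C1O[C@@H]([C@H](C)C(C)(OC(=O)C(=O)OC)CC(C(C)=C)S(=O)(=O)c2ccccc2)CCC=C1 | intermediate
16 | cesium oxalate of the tertiary alcohol of 14 | O=C1O[C@@H]([C@H](C)C(C)(OC(=O)C(=O)[O-])CC(C(C)=C)S(=O)(=O)c2ccccc2)CCC=C1.[Cs+] | intermediate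
17 | bridged lactone: 6,7-dimethyl-6-[3-methyl-2-(phenylsulfonyl)but-3-en-1-yl]-2-oxabicyclo[3.2.2]nonan-3-one (C5–C10 formed, O3–C8 lactone intact) | O=C1C[C@H]2CC[C@@H](O1)[C@H](C)[C@@]2(C)CC(C(C)=C)S(=O)(=O)c1ccccc1 | intermediate
18 | 3α-hydroxy-7-(phenylsulfonyl)-10βH-eremophil-11-en-8-one (C7 epimers) | C=C(C)C1(S(=O)(=O)c3ccccc3)C[C@@]2(C)[C@H](CC[C@@H](O)[C@@H]2C)CC1=O | intermediate
19 | 3α,9β-dihydroxy-7-(phenylsulfonyl)-10βH-eremophil-11-en-8-one | C=C(C)C1(S(=O)(=O)c3ccccc3)C[C@@]2(C)[C@H](CC[C@@H](O)[C@@H]2C)[C@@H](O)C1=O | intermediate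
20 | 3α,9β-dihydroxy-10βH-eremophil-11-en-8-one | C=C(C)[C@H]1C[C@@]2(C)[C@H](CC[C@@H](O)[C@@H]2C)[C@@H](O)C1=O | intermediate
21 | angelic acid | C/C=C(/C)C(=O)O | starting material
22 | (Z)-2-methylbut-2-enoic 2,4,6-trichlorobenzoic anhydride | C/C=C(/C)C(=O)OC(=O)c1c(Cl)cc(Cl)cc1Cl | intermediate
23 | CNP0174755.1, 3α,9β-bis(angeloyloxy)-10βH-eremophil-11-en-8-one | C=C(C)[C@H]1C[C@@]2(C)[C@H](CC[C@@H](OC(=O)/C(C)=C\C)[C@@H]2C)[C@@H](OC(=O)/C(C)=C\C)C1=O | target

**Step count.** 16 steps in total; the longest linear sequence is 15 steps (steps 1–5 and 7–16).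

**Steps most likely to fail**

Step 13 (proposed new method). The proton relay may be lost to adventitious water, so that the sequence stops at the bridged lactone. The planar C5 radical may show poor facial discrimination. The acyl transfer may also reverse, because the quaternary C7 of the product carries a 1,3-diaxial interaction. The fallback separates the two events with known chemistry and sets out from 14. Oxalyl chloride followed by N-hydroxyphthalimide and Et3N should give the tert-alkyl N-phthalimidoyl oxalate F1. Reductive photoredox fragmentation of F1 (Ru(bpy)3(PF6)2, Hantzsch ester, i-Pr2NEt·HBF4, CH2Cl2, blue LEDs) generates the same C5 radical, which cyclises onto the tethered enoate and is terminated by hydrogen-atom transfer, so that 17 is isolated. Treating 17 with LiN(SiMe3)2 (2.2 equiv, THF, −78 → 0 °C) then effects the intramolecular C-acylation of the sulfone carbanion by the lactone, and the sequence returns to the route at 18.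

Step 15. Over-reduction may remove the C9 oxygen, γ-protonation of the dienolate may move the double bond into conjugation, and facial control in the C7 protonation may be poor. The fallback changes the order of events and sets out from 18. Desulfonylation of 18 itself with SmI2 (THF/MeOH, −78 °C), where no α-oxygen is present, should give 3α-hydroxy-10βH-eremophil-11-en-8-one F2. Kinetic deprotonation at the less hindered C9 methylene (LiN(i-Pr)2, 2.2 equiv, Me3SiCl, THF, −78 °C) should give the bis-silyl compound F3, with a C3 trimethylsilyl ether and a C8–C9 silyl enol ether. Rubottom oxidation of F3 (dimethyldioxirane, acetone, −78 °C, then citric acid/MeOH) returns to the route at 20.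

Step 16. The angelate may isomerise Z to E (tiglate), the hindered C3 alcohol may acylate incompletely so that only one of the two required angeloyl groups is introduced, and base may shift the 11,12 double bond into conjugation. The fallback builds the Z-enoate on the substrate instead and sets out from 20. Esterification with 2-(diphenoxyphosphoryl)propanoic acid (EDC·HCl, cat. DMAP, CH2Cl2) should give the bis(phosphonopropanoate) F4. A Z-selective Horner–Wadsworth–Emmons olefination of F4 with acetaldehyde (diaryl phosphonate variant; NaI, DBU, THF, −78 → 0 °C) then forms both angelate groups and returns to the route at 23.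

**Further compounds**
F1 | step 13 | N-phthalimidoyl oxalate of the tertiary alcohol of 14 | O=C1O[C@@H]([C@H](C)C(C)(OC(=O)C(=O)ON3C(=O)c4ccccc4C3=O)CC(C(C)=C)S(=O)(=O)c2ccccc2)CCC=C1
F2 | step 15 | 3α-hydroxy-10βH-eremophil-11-en-8-one | C=C(C)[C@H]1C[C@@]2(C)[C@H](CC[C@@H](O)[C@@H]2C)CC1=O
F3 | step 15 | 3α,8-bis(trimethylsilyloxy)-10βH-eremophila-8,11-diene | C=C(C)[C@H]1C[C@@]2(C)[C@H](CC[C@@H](O[Si](C)(C)C)[C@@H]2C)C=C1O[Si](C)(C)C
F4 | step 16 | 3α,9β-bis[2-(diphenoxyphosphoryl)propanoyloxy]-10βH-eremophil-11-en-8-one | C=C(C)[C@H]1C[C@@]2(C)[C@H](CC[C@@H](OC(=O)C(C)P(=O)(Oc3ccccc3)Oc3ccccc3)[C@@H]2C)[C@@H](OC(=O)C(C)P(=O)(Oc3ccccc3)Oc3ccccc3)C1=O
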